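**Plan**

The first cut removes the two C–CH3 bonds at the quaternary carbon of the cyclohexadienone ring B. That carbon lies between the two enolised C–OH carbons, so ring B is an acetylphloroglucinol ring methylated twice at its only C–H, while benzene ring A (butanoyl, two OH, OCH3, CH3, CH2) has no C–H left.
The second cut is the CH2–ring B bond, giving an ortho-quinone methide of aspidinol (stored as its Mannich base) and 2,4,6-trihydroxyacetophenone. Aspidinol is cut back to 2-methylphloroglucinol through its O–CH3 and butanoyl–ring bonds.
Forward: ring A is butanoylated, O-methylated and aminomethylated, then joined through the CH2 group to the second benzene ring, and ring B is dearomatised in the last step. No ring is formed at any stage.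
The target has no stereocentre (the quaternary carbon carries two identical methyl groups), so no stereocontrol is required.

Key step: step 5

Remark: the target is a β-triketone with mobile enol tautomers; the enol form of the given structure is taken as the compound to be made.

**Route**

Step 1
Reactants: 1 2-methylphloroglucinol; 2 butyryl chloride
Product: 3 1-(2,4,6-trihydroxy-3-methylphenyl)butan-1-one
Conditions: AlCl3 (3.5 equiv), PhNO2, rt → 60 °C; ice/aq. HCl work-up
Reagents that add atoms: none
Why: Friedel–Crafts C-acylation of the electron-rich triol takes place at either of its two equivalent free ring carbons, and the new ketone deactivates the ring against a second acylation (any O-ester formed first should undergo Fries rearrangement under the same conditions).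

Step 2
Reactants: 3 1-(2,4,6-trihydroxy-3-methylphenyl)butan-1-one
Product: 4 aspidinol, 1-(2,6-dihydroxy-4-methoxy-3-methylphenyl)butan-1-one
Conditions: Me2SO4 (1.0 equiv), K2CO3 (1.0 equiv), acetone, rt → reflux
Reagents that add atoms: dimethyl sulfate, COS(=O)(=O)OC
Why: Williamson-type O-methylation with one equivalent of a hard methylating agent and a weak carbonate base should take the hydroxyl para to the ketone, which is the most acidic and is not hydrogen-bonded to the carbonyl, as in the standard preparation of 4-O-methyl phloroacylphenones.

Step 3
Reactants: 4 aspidinol
Product: 5 1-{3-[(dimethylamino)methyl]-2,6-dihydroxy-4-methoxy-5-methylphenyl}butan-1-one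
Conditions: 37% aq. CH2O, 40% aq. Me2NH (excess), EtOH, 0 °C → rt
Reagents that add atoms: formaldehyde, C=O; dimethylamine, CNC
Why: Mannich aminomethylation, in which the iminium ion from formaldehyde and dimethylamine attacks the only unsubstituted ring carbon of aspidinol (ortho and para to hydroxyl groups), while the excess amine keeps the product as the benzylic amine instead of letting it condense with a second aspidinol.

Step 4
Reactants: 5 1-{3-[(dimethylamino)methyl]-2,6-dihydroxy-4-methoxy-5-methylphenyl}butan-1-one; 6 2,4,6-trihydroxyacetophenone (3 equiv)
Product: 8 1-[3-(3-acetyl-2,4,6-trihydroxybenzyl)-2,6-dihydroxy-4-methoxy-5-methylphenyl]butan-1-one, via ortho-quinone methide 7 (not isolated)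
Conditions: 1,4-dioxane, 100 °C, N2 sweep to remove Me2NH
Reagents that add atoms: none
Why: Thermal elimination of dimethylamine from the ortho-hydroxybenzylamine gives ortho-quinone methide 7, which undergoes Michael-type C-addition by 6 at one of its two equivalent free ring carbons and rearomatises; ring A has no free carbon and cannot self-condense, and the excess of 6 suppresses double benzylation.

Step 5
Reactants: 8 1-[3-(3-acetyl-2,4,6-trihydroxybenzyl)-2,6-dihydroxy-4-methoxy-5-methylphenyl]butan-1-one; 9 iodomethane (about 2.2 equiv)
Product: 11 2-acetyl-6-[(3-butanoyl-2,4-dihydroxy-6-methoxy-5-methylphenyl)methyl]-3,5-dihydroxy-4,4-dimethylcyclohexa-2,5-dien-1-one (the target), via mono-C-methylated diarylmethane 10 (not isolated)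
Conditions: NaOMe (about 6 equiv), MeOH, 0 °C → rt; then 1 M HCl, crystallisation
Reagents that add atoms: none
Why: NaOMe turns 8 into a polyphenoxide whose acetylphloroglucinol ring B is an ambident anion; its single hydrogen-bearing ring carbon attacks iodomethane in an SN2 step to give 10, and after renewed deprotonation the same carbon is methylated again, which creates the quaternary C(CH3)2 and leaves ring B as the enolate of a cyclohexadienone β-triketone that acidification converts into 11. The closest known reaction type is the exhaustive C-methylation of acylphloroglucinols by iodomethane and alkoxide that delivers acylfilicinic acids. The step closes no ring and creates no stereocentre, since the new quaternary carbon carries two identical methyl groups. It needs carbon- over oxygen-alkylation, ring B over ring A, and in the second alkylation the methyl-bearing carbon over the arylmethyl-bearing one. Hydrogen bonding of the phenoxide oxygens by methanol and the soft iodide electrophile favour attack through carbon, ring A has no C–H and its two phenoxides are tied into the butanoyl chromophore, and the arylmethyl-bearing carbon is the more hindered site. The dearomatised product anion is a delocalised vinylogous carboxylate of low nucleophilicity, and keeping iodomethane near two equivalents at 0 °C should limit both a third methylation and base-induced exchange of the methylene bridge.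

**Compound list**

1 | 2-methylphloroglucinol (2-methylbenzene-1,3,5-triol) | Cc1c(O)cc(O)cc1O | starting material
2 | butyryl chloride (butanoyl chloride) | CCCC(Cl)=O | starting material
3 | 1-(2,4,6-trihydroxy-3-methylphenyl)butan-1-one | CCCC(=O)c1c(O)c(C)c(O)cc1O | intermediate
4 | aspidinol, 1-(2,6-dihydroxy-4-methoxy-3-methylphenyl)butan-1-one | CCCC(=O)c1c(O)c(C)c(OC)cc1O | intermediate
5 | 1-{3-[(dimethylamino)methyl]-2,6-dihydroxy-4-methoxy-5-methylphenyl}butan-1-one | CCCC(=O)c1c(O)c(C)c(OC)c(CN(C)C)c1O | intermediate
6 | 2,4,6-trihydroxyacetophenone | CC(=O)c1c(O)cc(O)cc1O | starting material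
7 | ortho-quinone methide, 2-butanoyl-3-hydroxy-5-methoxy-4-methyl-6-methylidenecyclohexa-2,4-dien-1-one (not isolated) | CCCC(=O)C1=C(O)C(C)=C(OC)C(=C)C1=O | intermediate
8 | 1-[3-(3-acetyl-2,4,6-trihydroxybenzyl)-2,6-dihydroxy-4-methoxy-5-methylphenyl]butan-1-one | CCCC(=O)c1c(O)c(C)c(OC)c(Cc2c(O)cc(O)c(C(C)=O)c2O)c1O | intermediate
9 | iodomethane | CI | starting material
10 | mono-C-methylated diarylmethane, 1-[3-(3-acetyl-2,4,6-trihydroxy-5-methylbenzyl)-2,6-dihydroxy-4-methoxy-5-methylphenyl]butan-1-one (not isolated) | CCCC(=O)c1c(O)c(C)c(OC)c(Cc2c(O)c(C)c(O)c(C(C)=O)c2O)c1O | intermediate
11 | 2-acetyl-6-[(3-butanoyl-2,4-dihydroxy-6-methoxy-5-methylphenyl)methyl]-3,5-dihydroxy-4,4-dimethylcyclohexa-2,5-dien-1-one | CCCC(=O)c1c(O)c(C)c(OC)c(CC2=C(O)C(C)(C)C(O)=C(C(C)=O)C2=O)c1O | target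

**Step count**

Total steps: 5. Longest linear sequence: 5 steps (1 → 3 → 4 → 5 → 8 → 11); compounds 2, 6 and 9 are purchased.

**Steps most likely to fail**

1. Step 5. The alkylation may not stop cleanly: a third methyl group may enter at the arylmethyl-bearing carbon of ring B or dearomatise ring A, oxygen may be methylated in competition, and the alkoxide medium may cleave the methylene bridge by retro-Michael reaction and recombine the halves into symmetric dimers. The fallback moves the dimethylation ahead of the bridge formation. Compound 6 would be C-methylated twice with iodomethane 9 and NaOMe in MeOH to give 2-acetyl-3,5-dihydroxy-4,4-dimethylcyclohexa-2,5-dien-1-one (acetylfilicinic acid) F1, which has a single nucleophilic ring C–H and no second ring to be spared. Heating F1 with Mannich base 5 in dioxane should then give 11 directly by conjugate addition to ortho-quinone methide 7. This fallback sets out from 6 and 5 and rejoins the route at 11.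

2. Step 4. The nucleophile 6 has two free ring carbons, so double benzylation may compete, and heat together with the liberated amine may cause exchange of the methylene bridge. The fallback uses a nucleophile with only one free carbon. Friedel–Crafts acetylation of 1 (acetyl chloride, AlCl3, PhNO2) would give 1-(2,4,6-trihydroxy-3-methylphenyl)ethan-1-one F2. Heating F2 with 5 in dioxane should give 10 as an isolated compound, which then needs only one C-methylation under the conditions of step 5 (one equivalent less of iodomethane) to reach 11. This fallback sets out from 1 and 5 and rejoins the route at 10.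

3. Step 2. Site selection among three hydroxyl groups may be poor, and methylation may run on to di-ethers. The fallback replaces selective protection by selective deprotection. Exhaustive O-methylation of 3 (excess Me2SO4, K2CO3, acetone, reflux) would give 1-(2,4,6-trimethoxy-3-methylphenyl)butan-1-one F3. BCl3 in CH2Cl2 (−78 °C → rt) should then cleave the two methyl ethers ortho to the ketone through the boron chelate and leave the para ether, giving 4. This fallback sets out from 3 and rejoins the route at 4.

**Further compounds**

F1 | step 5 | 2-acetyl-3,5-dihydroxy-4,4-dimethylcyclohexa-2,5-dien-1-one (acetylfilicinic acid) | CC(=O)C1=C(O)C(C)(C)C(O)=CC1=O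
F2 | step 4 | 1-(2,4,6-trihydroxy-3-methylphenyl)ethan-1-one | CC(=O)c1c(O)c(C)c(O)cc1O
F3 | step 2 | 1-(2,4,6-trimethoxy-3-methylphenyl)butan-1-one | CCCC(=O)c1c(OC)c(C)c(OC)cc1OC
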